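**Retrosynthetic overview**

1. The target is the 15-acetate of PGA2 methyl ester. The C10=C11 enone and the C15 acetate are made together at the end from a C11,C15-diol (PGE level) by acetylation and β-elimination of the C11 acetate.
2. Key disconnection C4–C5: a C5–C20 fragment carrying a Z-alkenyl iodide at C5 is joined to the C1–C4 radical released from the N-hydroxyphthalimide ester of glutaric acid monomethyl ester, by nickel-electrocatalytic decarboxylative alkenylation.
3. Enabling feature: the isolated cis C5=C6 olefin ends at C5 in a bond to a primary CH2 (C4) three carbons from the ester carbon C1, so C1–C4 is a glutaric half-ester minus CO2. The C5=C6–C7 allyl unit hangs on C8, next to the C9 ketone of the five-membered ring, so it can enter as an allylic electrophile that already carries the C5 iodide.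
4. The C5–C20 fragment comes from a one-flask three-component coupling on (R)-4-silyloxycyclopentenone. The bought C11 centre relays C12 (conjugate addition of the C13–C20 alkenyl donor, C15 bought) and C8 (enolate alkylation with (Z)-1,3-diiodopropene), and is erased in the last step.
5. Rings: the only ring, the cyclopentane, is purchased; no ring is formed in the route.

Key step: step 7

Remark: prostaglandin numbering is used (C1 ester carbon, C8 and C12 the ring carbons bearing the chains, C9 the ketone, C15 the acetoxy carbon); the target is read as 8R,12S,15S, 5Z,13E, and the four starting materials are assumed to be purchasable as single isomers.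

**Route**

Step 1
Reactants: 1 (S)-oct-1-yn-3-ol
Product: 2 (S)-tert-butyldimethyl(oct-1-yn-3-yloxy)silane
Conditions: TBSCl, imidazole, DMF, 0 °C → rt
Reagents that add atoms: tert-butyldimethylsilyl chloride, CC(C)(C)[Si](C)(C)Cl
Why: Imidazole-promoted silylation (standard TBS protection) of the secondary propargylic alcohol; the bought C15 centre is not touched.

Step 2
Reactants: 2 (S)-tert-butyldimethyl(oct-1-yn-3-yloxy)silane
Product: 4 (S,E)-tert-butyl[(1-iodooct-1-en-3-yl)oxy]dimethylsilane, via alkenylzirconocene chloride 3 (not isolated)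
Conditions: Cp2Zr(H)Cl, THF, rt; then I2, 0 °C
Reagents that add atoms: iodine, II
Why: Schwartz hydrozirconation adds Zr–H syn with zirconium on the terminal carbon, and iodinolysis of the C–Zr bond goes with retention, so the E-alkenyl iodide should form without affecting C15.

Step 3
Reactants: 5 ethyl (Z)-3-iodoacrylate
Product: 6 (Z)-3-iodoprop-2-en-1-ol
Conditions: DIBAL-H (2.2 equiv), CH2Cl2, −78 °C; Rochelle salt work-up
Reagents that add atoms: none
Why: DIBAL-H 1,2-reduction of the conjugated ester at low temperature should give the allylic alcohol with the Z-iodoalkene intact.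

Step 4
Reactants: 6 (Z)-3-iodoprop-2-en-1-ol
Product: 7 (Z)-1,3-diiodoprop-1-ene
Conditions: PPh3, I2, imidazole, CH2Cl2, 0 °C, dark; used freshly
Reagents that add atoms: iodine, II
Why: Appel-type iodination replaces the primary allylic hydroxyl by SN2 displacement of the oxyphosphonium group, leaving the vinylic C–I bond and the Z geometry unchanged.

Step 5
Reactants: 8 glutaric acid monomethyl ester (5-methoxy-5-oxopentanoic acid)
Product: 9 1,3-dioxoisoindolin-2-yl methyl pentanedioate
Conditions: N-hydroxyphthalimide, DIC, DMAP (cat.), CH2Cl2, rt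
Reagents that add atoms: N-hydroxyphthalimide, O=C1c2ccccc2C(=O)N1O
Why: Carbodiimide (Steglich-type) esterification of the free acid gives the redox-active ester while the methyl ester is inert.

Step 6
Reactants: 4 (S,E)-tert-butyl[(1-iodooct-1-en-3-yl)oxy]dimethylsilane, 10 (R)-4-(tert-butyldimethylsilyloxy)cyclopent-2-en-1-one, 7 (Z)-1,3-diiodoprop-1-ene
Product: 14 (2R,3R,4R)-4-(tert-butyldimethylsilyloxy)-3-[(S,E)-3-(tert-butyldimethylsilyloxy)oct-1-enyl]-2-[(Z)-3-iodoprop-2-enyl]cyclopentan-1-one, via alkenyllithium 11 (not isolated), via lithium alkenyldimethylzincate 12 (not isolated), via zinc enolate 13 (not isolated)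
Conditions: 4, t-BuLi (2 equiv), Et2O, −78 °C; Me2Zn (1 equiv), −78 → 0 °C; 10, THF, −78 °C; HMPA, then 7 (excess), −78 → −40 °C; aq. NH4Cl
Reagents that add atoms: none
Why: Three-component prostaglandin coupling (tandem conjugate addition–enolate alkylation, organozincate variant): iodine–lithium exchange and zincate formation give a soft alkenyl donor that should add at C12 anti to the C11 silyloxy group, and the resulting zinc enolate, activated by HMPA, should be C-alkylated at C8 by SN2 attack on the allylic CH2–I of 7 anti to the new C12 chain, so C12 and C8 are both relayed from C11 in one flask while the vinylic iodide of 7 stays inert.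

Step 7
Reactants: 14 (2R,3R,4R)-4-(tert-butyldimethylsilyloxy)-3-[(S,E)-3-(tert-butyldimethylsilyloxy)oct-1-enyl]-2-[(Z)-3-iodoprop-2-enyl]cyclopentan-1-one, 9 1,3-dioxoisoindolin-2-yl methyl pentanedioate
Product: 15 PGE2 methyl ester 11,15-bis(tert-butyldimethylsilyl) ether
Conditions: 9 (1.5–2 equiv), NiCl2·6H2O (10 mol %), 2,2′-bipyridine (10 mol %), AgNO3 (0.3 equiv), DMF, Mg(+)/RVC(−), undivided cell, constant current, rt
Reagents that add atoms: none
Why: Cathodic reduction should generate low-valent Ni(bpy), which adds oxidatively to the C5–I bond of 14, while single-electron reduction of 9 (by Ni(I) or at the silver-coated cathode) cleaves the N–O bond and expels CO2 and phthalimide anion to leave the primary radical •CH2CH2CH2CO2Me; capture of this radical by the alkenyl–Ni(II) species and reductive elimination from Ni(III) forge C4–C5. The closest known reaction type is the nickel-electrocatalytic decarboxylative alkenylation of N-hydroxyphthalimide esters with alkenyl halides on a silver-nanoparticle cathode, a C(sp2)–C(sp3) coupling of this class. No ring is closed and no stereocentre is created; the 5Z geometry is carried over from 14 because alkenyl–nickel intermediates couple with retention. The step needs chemoselectivity for the C5–I bond over the C9 ketone, the two silyl ethers and the 13E olefin, which the mild potential set by the sacrificial Mg anode and the nickel mediator should secure. Running the coupling at the C11-silyloxy (PGE) oxidation level keeps the C10=C11 enone, a radical acceptor, out of the substrate, and a primary radical without a β-leaving group cannot fragment or rearrange before capture.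

Step 8
Reactants: 15 PGE2 methyl ester 11,15-bis(tert-butyldimethylsilyl) ether
Product: 16 PGE2 methyl ester
Conditions: HF·pyridine, MeCN, 0 °C → rt
Reagents that add atoms: none
Why: Fluoride-mediated desilylation under buffered acidic conditions should cleave both TBS ethers while sparing the β-hydroxy ketone and the C8 centre, which basic fluoride sources would endanger.

Step 9
Reactants: 16 PGE2 methyl ester
Product: 18 PGA2 methyl ester 15-acetate (target), via PGE2 methyl ester diacetate 17 (not isolated)
Conditions: Ac2O, pyridine, DMAP (cat.), CH2Cl2, 0 °C → rt; then Et3N, rt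
Reagents that add atoms: acetic anhydride, CC(=O)OC(C)=O
Why: DMAP-catalysed acetylation esterifies both hydroxyls, and the C11 acetate, lying β to the C9 ketone, should then be lost by E1cB elimination to give the C10=C11 enone, whereas the allylic C15 acetate has no such pathway and C8/C12 keep their stable trans arrangement.

**Compound list**

1 | (S)-oct-1-yn-3-ol | CCCCC[C@@H](C#C)O | starting material
2 | (S)-tert-butyldimethyl(oct-1-yn-3-yloxy)silane | CCCCC[C@@H](C#C)O[Si](C)(C)C(C)(C)C | intermediate
3 | (S,E)-[3-(tert-butyldimethylsilyloxy)oct-1-enyl]zirconocene chloride | CCCCC[C@@H](/C=C/[Zr](Cl)(C1C=CC=C1)C1C=CC=C1)O[Si](C)(C)C(C)(C)C | intermediate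
4 | (S,E)-tert-butyl[(1-iodooct-1-en-3-yl)oxy]dimethylsilane | CCCCC[C@@H](/C=C/I)O[Si](C)(C)C(C)(C)C | intermediate
5 | ethyl (Z)-3-iodoacrylate | CCOC(=O)/C=C\I | starting material
6 | (Z)-3-iodoprop-2-en-1-ol | OC/C=C\I | intermediate
7 | (Z)-1,3-diiodoprop-1-ene | IC/C=C\I | intermediate
8 | glutaric acid monomethyl ester | COC(=O)CCCC(=O)O | starting material
9 | 1,3-dioxoisoindolin-2-yl methyl pentanedioate | COC(=O)CCCC(=O)ON1C(=O)c2ccccc2C1=O | intermediate
10 | (R)-4-(tert-butyldimethylsilyloxy)cyclopent-2-en-1-one | O=C1C=C[C@H](O[Si](C)(C)C(C)(C)C)C1 | starting material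
11 | (S,E)-[3-(tert-butyldimethylsilyloxy)oct-1-enyl]lithium | CCCCC[C@@H](/C=C/[Li])O[Si](C)(C)C(C)(C)C | intermediate
12 | lithium (S,E)-[3-(tert-butyldimethylsilyloxy)oct-1-enyl]dimethylzincate | CCCCC[C@@H](/C=C/[Zn-](C)C)O[Si](C)(C)C(C)(C)C.[Li+] | intermediate
13 | lithium dimethylzinc C8=C9 enolate of the 1,4-adduct (C12 chain trans to the C11 silyloxy group) | CCCCC[C@@H](/C=C/[C@H]1[C@@H](CC(O[Zn-](C)C)=C1)O[Si](C)(C)C(C)(C)C)O[Si](C)(C)C(C)(C)C.[Li+] | intermediate
14 | (2R,3R,4R)-4-(tert-butyldimethylsilyloxy)-3-[(S,E)-3-(tert-butyldimethylsilyloxy)oct-1-enyl]-2-[(Z)-3-iodoprop-2-enyl]cyclopentan-1-one | CCCCC[C@@H](/C=C/[C@H]1[C@@H](CC(=O)[C@@H]1C/C=C\I)O[Si](C)(C)C(C)(C)C)O[Si](C)(C)C(C)(C)C | intermediate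
15 | PGE2 methyl ester 11,15-bis(tert-butyldimethylsilyl) ether | CCCCC[C@@H](/C=C/[C@H]1[C@@H](CC(=O)[C@@H]1C/C=C\CCCC(=O)OC)O[Si](C)(C)C(C)(C)C)O[Si](C)(C)C(C)(C)C | intermediate
16 | PGE2 methyl ester | CCCCC[C@@H](/C=C/[C@H]1[C@@H](CC(=O)[C@@H]1C/C=C\CCCC(=O)OC)O)O | intermediate
17 | PGE2 methyl ester 11,15-diacetate | CCCCC[C@@H](/C=C/[C@H]1[C@@H](CC(=O)[C@@H]1C/C=C\CCCC(=O)OC)OC(C)=O)OC(C)=O | intermediate
18 | PGA2 methyl ester 15-acetate, methyl (5Z,13E,15S)-15-acetoxy-9-oxoprosta-5,10,13-trienoate | CCCCC[C@@H](/C=C/[C@H]1C=CC(=O)[C@@H]1C/C=C\CCCC(=O)OC)OC(C)=O | target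

**Step count and risks**

Total step count: 9. Longest linear sequence: 6 steps (1, 2, 6, 7, 8, 9).

Steps most likely to fail:

Step 7. The alkenyl–nickel intermediate may lose its Z geometry, may add to the C9 carbonyl four atoms away (closing a second five-membered ring), or the radical may dimerise or be reduced faster than it is captured. The fallback replaces the radical coupling by a two-electron, stereoretentive Negishi coupling. It sets out from 14: zinc insertion (Zn dust, LiCl, THF) into commercial methyl 4-bromobutanoate gives (4-methoxy-4-oxobutyl)zinc bromide F1, which is coupled with 14 under Pd(PPh3)4 or PdCl2(dppf) in THF/DMA at rt. It comes back to the route at 15.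

Step 6. C-alkylation of the zinc enolate may be slow enough for proton transfer and β-elimination of the C11 silyloxy group to compete, or the diiodide may be consumed by SN2′ attack or dehydroiodination. The fallback brings in C5–C7 at the alkyne oxidation level with a propargylic electrophile, the most reactive class for this enolate. It sets out from 4 and 10: the same addition sequence is quenched with 3-(trimethylsilyl)prop-2-ynyl bromide in place of 7 to give the 2-[3-(trimethylsilyl)prop-2-ynyl] ketone F2. Iododesilylation (NIS, AgNO3 cat., DMF) gives the 2-(3-iodoprop-2-ynyl) ketone F3, and cis-selective diimide reduction (2-nitrobenzenesulfonyl hydrazide, Et3N, THF/i-PrOH) delivers the Z-iodoalkene. It comes back to the route at 14.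

Step 9. Once the enone has formed, base may move the ring double bond into conjugation with C12 and C8 or epimerise C8; alternatively, elimination may stop at the diacetate. The fallback separates the two events and forms the enone under acid. It sets out from 16: acid-catalysed dehydration (AcOH/H2O 9:1, 60 °C) gives PGA2 methyl ester F4, which is acetylated at C15 with Ac2O/pyridine at 0 °C without DMAP. It comes back to the route at 18.

**Further compounds**

F1 | step 7 | (4-methoxy-4-oxobutyl)zinc bromide | COC(=O)CCC[Zn]Br
F2 | step 6 | (2R,3R,4R)-4-(tert-butyldimethylsilyloxy)-3-[(S,E)-3-(tert-butyldimethylsilyloxy)oct-1-enyl]-2-[3-(trimethylsilyl)prop-2-ynyl]cyclopentan-1-one | CCCCC[C@@H](/C=C/[C@H]1[C@@H](CC(=O)[C@@H]1CC#C[Si](C)(C)C)O[Si](C)(C)C(C)(C)C)O[Si](C)(C)C(C)(C)C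
F3 | step 6 | (2R,3R,4R)-4-(tert-butyldimethylsilyloxy)-3-[(S,E)-3-(tert-butyldimethylsilyloxy)oct-1-enyl]-2-(3-iodoprop-2-ynyl)cyclopentan-1-one | CCCCC[C@@H](/C=C/[C@H]1[C@@H](CC(=O)[C@@H]1CC#CI)O[Si](C)(C)C(C)(C)C)O[Si](C)(C)C(C)(C)C
F4 | step 9 | PGA2 methyl ester, methyl (5Z,13E,15S)-15-hydroxy-9-oxoprosta-5,10,13-trienoate | CCCCC[C@@H](/C=C/[C@H]1C=CC(=O)[C@@H]1C/C=C\CCCC(=O)OC)O
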